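## Structural features

The target 11 is 2,5,6-tribromo-1-methylindole-3-carbaldehyde: a benzene ring (C3a, C4 to C7, C7a) fused along the C3a–C7a bond to an N-methylpyrrole ring (N1, C2, C3). The pyrrole half carries bromine on C2 and a formyl group on the neighbouring C3; the benzo half carries bromine on the adjacent carbons C5 and C6 and hydrogen on C4 and C7. The molecule is flat and achiral, so the only stereocentres in the plan are the two adjacent ring-fusion carbons C3a and C7a of the dihydro compounds 5 and 6, and they are erased on aromatisation. The fragile groups are the aldehyde and the C2 bromide, which together form a vinylogous acyl bromide open to addition–elimination, and the three C–Br bonds, which rule out organolithium, reductive and palladium chemistry late in the route. The real difficulty is regiochemical: electrophilic bromination of a simple N-methylindole attacks C3 and C2 first and gives no clean 5,6-pattern, so the two benzo bromines are best built in with the ring. The key step exploits the local symmetry of the benzo ring: the unit C4–C5(Br)–C6(Br)–C7 is symmetric about the bisector of the C3a–C7a bond and can be delivered intact as a symmetric dibromodiene laid across the C2=C3 bond of a pyrrole. The Br/CHO pair on C2/C3 is the fingerprint of a Vilsmeier-type haloformylation of a lactam, so C2 must pass through the carbonyl oxidation level before the last step.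

## Logic of the disconnections

11 ⇒ 9 (through 10). The C3–C(formyl) bond and the C2–Br bond are cut together. A bromine on C2 beside a formyl group on C3 is what a Vilsmeier-type bromoformylation writes onto a lactam with a free C3 methylene, so both groups trace back to the carbonyl and the CH2 of 9. The gain is that the aldehyde and the activated C2 bromide are absent from every earlier compound. The forward step needs a bromide-based reagent (POBr3, not POCl3, to exclude a C2 chloride) and a hydrolytic work-up that converts 10 into 11 without displacing the C2 bromine.

9 ⇒ 7 (through 8). The C2–O bond is cut; no carbon–carbon bond changes. This is an oxidation-level adjustment: 7 is what the annulation can deliver, 9 is what the last step needs. The gain is the removal of the only atom that neither building block contains. The forward step must oxygenate C2 of an indole whose C3 is free. A sulfoxide/HCl oxidation is set aside, because the activated sulfoxide would be expected to be captured at the free C3 as a sulfonium salt. C3 chlorination to 8 followed by acid hydrolysis is used instead.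

7 ⇒ 6. Hydrogen is added back to C3a and C7a; no skeletal bond is cut. This uncovers a cyclohexa-1,3-diene with an sp3 ring fusion, the retron of a cheletropic extrusion, so the benzene ring becomes reachable by cycloaddition. The forward step needs an oxidant that takes hydride from C7a quickly and does not attack the electron-rich product. Both stereocentres disappear, so their configuration needs no control.

6 ⇒ 3 + 4 (through 5). After formal re-insertion of SO2 across C4 and C7, the C3a–C4 and C7–C7a bonds are cut. The cut is placed there because the C5(Br)–C6(Br) edge makes the four benzo carbons a symmetric unit, so no regiochemistry can arise, and both bromines come from one bought compound. The gain is the largest of the route: one ring, two carbon–carbon bonds and both benzo bromines in one operation from two small symmetric partners. The demand is severe: the aromatic 4 has to act once as a 2π component and not as a nucleophile for substitution, 3 must not dimerise first, and 6 must not add a second diene. A 2-oxygenated analogue of 4 would carry the C2 oxygen through and save the later oxidation, but its more nucleophilic ring would favour conjugate addition with bromide loss at C3 of 3. So 4 is kept as it is, in large excess, with slow addition of 3.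

3 ⇒ 1 (through 2). The two S–O bonds are cut. 1 is commercial and already holds the two bromines on adjacent carbons, so the diene is one step away. The forward step needs an oxidant strong enough for an electron-poor thiophene yet neutral and free of water, and 3 must be used without storage because C2 and C5 are unsubstituted.

## Other disconnections considered

Alternative 1: The cut is the C3–C3a bond, made by ring contraction. Heating the diazo dione A1 (6,7-dibromo-3-diazo-1-methylquinoline-2,4-dione) in methanol would expel N2 and shift the aryl carbon from the C4 carbonyl carbon to the carbene carbon. The six-membered lactam contracts to the five-membered one and the old C4 carbon ends as the methyl ester on C3 of A2 (methyl 5,6-dibromo-2-hydroxy-1-methylindole-3-carboxylate).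
- In its favour: this Wolff contraction is an established reaction, the benzene ring stays aromatic throughout, and A2 already carries the C2 oxygen that the chosen plan must introduce in step 4. On precedent and robustness of the key step it is the better plan. Hydrolysis and decarboxylation of A2 would give 9, so both plans share step 5.
- Against it, on structure: the bromines must come from a 3,4-dibrominated aniline whose ring closure can occur at either ortho position. The 6,7-pattern of A1 is therefore not guaranteed in the way the symmetric diene 3 guarantees C5/C6. The C3 carbon arrives at the ester level and is thrown away again.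
- Against it, on mechanism: migration of the amide nitrogen could compete with aryl migration, an ambiguity that the pair 3/4 does not have. A diazo compound must be heated, which is no safer than handling 3; on this point the two are about equal.
- Step economy: about three steps to A1, one contraction, one to 9 and one to 11, that is about six against five. The difference is small.

Alternative 2: The cut is the C5–C6 bond. Heating the enediyne A3 (methyl 4,5-bis(bromoethynyl)-1-methylpyrrole-2-carboxylate) with a hydrogen-atom donor would join the two bromine-bearing alkyne termini by Bergman cycloaromatisation. The 1,4-diradical at C4/C7 would take up two hydrogen atoms to give A4 (methyl 5,6-dibromo-1-methylindole-2-carboxylate).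
- In its favour: the bromine positions are fixed by construction, which equals the chosen plan. The key step gives a fully aromatic indole directly and the pyrrole never loses its aromaticity. On these two points it is better, since no dihydro compound such as 6 and no separate dehydrogenation are needed.
- Against it, on mechanism: fusion to a five-membered ring pulls the alkyne termini apart and raises the cyclisation barrier. The bromoalkyne termini are hindered and thermally labile. The diradical could abstract bromine instead of hydrogen.
- Against it, on structure: the C2 ester is a spectator that has to be removed (saponification, decarboxylation) to reach 7, after which steps 4 and 5 are still needed.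
- Step economy: three or four steps to A3 from a commercial pyrrole ester (dihalogenation, double Sonogashira coupling, alkyne bromination), one cyclisation, two to 7 and two to 11. That is eight or more against five.

Alternative 3: The cut is the C2=C3 bond. The keto formamide A5 (N-(2-acetyl-4,5-dibromophenyl)-N-methylformamide) would be reductively coupled with TiCl3 and zinc (low-valent titanium), closing the pyrrole ring to A6 (5,6-dibromo-1,3-dimethylindole).
- In its favour: intramolecular oxo-amide coupling is a reliable, precedented indole synthesis and gives the aromatic heterocycle directly. A6 already carries a carbon on C3, whereas the chosen plan adds that carbon only in the last step. On precedent and on early placement of the C3 carbon it is the better plan.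
- Against it, on structure: the C3 carbon is at the methyl level. After C2 bromination to A7 (2,5,6-tribromo-1,3-dimethylindole) a benzylic oxidation to the aldehyde would be needed next to a reactive C2 bromide. The bromine pattern of A5 cannot be set by brominating the parent aminoketone, because the amino group directs elsewhere, so A5 itself needs several steps.
- Against it, on mechanism: a strongly reducing titanium reagent in the presence of two aryl bromides raises a chemoselectivity question that the redox-neutral cycloaddition of 3 and 4 avoids. On the regiochemistry of ring closure the two plans are equal (none arises).
- Step economy: about three or four steps to A5, one coupling and two to 11, that is six or seven against five.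

Key step: step 2

Remark: 5 is drawn as the endo adduct (pyrroline ring anti to the SO2 bridge); the exo adduct would serve equally, since the bridge is lost and C3a/C7a are cis in both; racemates are drawn as one enantiomer.

## Route

Step 1
Reactants: 1 3,4-dibromothiophene
Product: 3 3,4-dibromothiophene 1,1-dioxide, via 3,4-dibromothiophene 1-oxide 2 (not isolated)
Conditions: DMDO (2.5 equiv, dilute solution in acetone), 0 °C → rt, dark; evaporate below 20 °C; use at once
Reagents that add atoms: dimethyldioxirane, CC1(C)OO1 (one oxygen atom per molecule, two in all)
Why: Electrophilic oxygen transfer from the dioxirane to sulfur, a known way to convert electron-poor halothiophenes into their S,S-dioxides under neutral conditions; the non-aromatic S-oxide 2 should be oxidised faster than 1. The only by-product is acetone, so 3 is obtained by cold evaporation without aqueous or acidic work-up, and no concentrated peroxide or peracid is handled.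

Step 2
Reactants: 3 3,4-dibromothiophene 1,1-dioxide; 4 N-methylpyrrole (1-methyl-1H-pyrrole)
Product: 6 cis-5,6-dibromo-1-methyl-3a,7a-dihydro-1H-indole (racemic), via bridged sulfone adduct 5 (not isolated)
Conditions: 4 (10 equiv), PhMe, 70 °C, Ar sweep; 3 in PhMe added over 5 h; volatiles removed below 30 °C; crude 6 kept under Ar and carried on
Reagents that add atoms: none
Why: Proposed new method: the non-aromatic, electron-poor dienyl sulfone 3 should add across the electron-rich C2=C3 bond of 4 in an inverse-electron-demand [4+2] cycloaddition, either concerted and asynchronous or stepwise (pyrrole C2 attacks a diene terminus, and the sulfonyl-stabilised allyl anion then closes onto C3 of the 2H-pyrrolium ion); the closest known reaction type is the Diels–Alder/SO2-extrusion annulation of halogenated thiophene 1,1-dioxides with alkenes, enol ethers and alkynes, extended here to a double bond of an aromatic pyrrole. The bridged sulfone 5 then loses SO2 in a thermally allowed cheletropic extrusion, leaving the cyclohexa-1,3-diene of 6 with both bromines on sp2 carbons. The six-membered ring is therefore closed by intermolecular cycloaddition, the C3a–C4 and C7–C7a bonds being formed on one face of the pyrrole bond, and not by cyclisation of a chain. The two new stereocentres C3a and C7a come out cis because addition to the C2=C3 bond is suprafacial (in the stepwise variant the tethered anion can reach only the face it started from); 6 is racemic, and the endo or exo sense of 5 is lost with the bridge. Regioselectivity is not an issue, since 3 is C2v-symmetric and the two C=C bonds of 4 are equivalent, and the N-methyl group removes any N–H that could add to the sulfone. What has to be secured is annulation in preference to substitution by proton loss (or bromide loss after attack at C3 of 3), to self-dimerisation of 3 and to a second addition at the enamine bond of 6: a tenfold excess of 4, slow addition of 3, moderate heat and an argon sweep that carries off SO2 are chosen for this.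

Step 3
Reactants: 6 cis-5,6-dibromo-1-methyl-3a,7a-dihydro-1H-indole
Product: 7 5,6-dibromo-1-methyl-1H-indole
Conditions: DDQ (1.05 equiv), PhMe, 0 °C → rt; filtration through basic alumina
Reagents that add atoms: none
Why: Quinone dehydrogenation of a cyclohexadiene: hydride abstraction from C7a (allylic and alpha to nitrogen) followed by loss of the C3a proton gives the aromatic benzo ring, and both stereocentres vanish here. One equivalent at low temperature should leave the C–Br bonds and the newly formed electron-rich indole untouched.

Step 4
Reactants: 7 5,6-dibromo-1-methyl-1H-indole
Product: 9 5,6-dibromo-1-methyl-1,3-dihydro-2H-indol-2-one, via 5,6-dibromo-3-chloro-1-methyl-1H-indole 8 (not isolated)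
Conditions: NCS (1.05 equiv), CH2Cl2, 0 °C → rt; solvent exchange; then AcOH, 85% aq. H3PO4, 100–110 °C
Reagents that add atoms: water, O (lactam oxygen of 9); N-chlorosuccinimide, O=C1CCC(=O)N1Cl (chlorine of 8 only, lost again)
Why: Electrophilic C3 chlorination of the N-methylindole by NCS, then the classical acid hydrolysis of a 3-haloindole to an oxindole: protonation at C3 gives a 3H-indolium ion, water adds at C2 and HCl is lost, leaving the 2-hydroxyindole tautomer of 9. The aryl bromides are inert to NCS and to hot aqueous acid, and the sequence avoids the C3 sulfonium formation expected from a sulfoxide/HCl oxidation of an indole with free C3.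

Step 5
Reactants: 9 5,6-dibromo-1-methyl-1,3-dihydro-2H-indol-2-one
Product: 11 2,5,6-tribromo-1-methyl-1H-indole-3-carbaldehyde, via C3 iminium bromide 10 (not isolated)
Conditions: POBr3 (2.5 equiv), DMF (3 equiv), CH2Cl2, 0 °C → reflux; then ice/H2O, rt
Reagents that add atoms: N,N-dimethylformamide, CN(C)C=O (formyl carbon); phosphorus oxybromide, O=P(Br)(Br)Br (C2 bromine); water, O (aldehyde oxygen)
Why: Vilsmeier–Haack–Arnold bromoformylation of an N-alkyl oxindole: the enol of 9 is aminomethylenated at C3 by the bromoiminium reagent, the lactam oxygen is activated and displaced by bromide at C2, and the aromatic iminium salt 10 is hydrolysed to the aldehyde on aqueous work-up. POBr3 replaces POCl3 so that the C2 halogen is bromine, and the deactivated benzo ring should not be formylated.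

## Compound list

1 | 3,4-dibromothiophene | Brc1cscc1Br | starting material
2 | 3,4-dibromothiophene 1-oxide | O=S1C=C(Br)C(Br)=C1 | intermediate (not isolated)
3 | 3,4-dibromothiophene 1,1-dioxide | O=S1(=O)C=C(Br)C(Br)=C1 | intermediate
4 | N-methylpyrrole (1-methyl-1H-pyrrole) | Cn1cccc1 | starting material
5 | endo-5,6-dibromo-1-methyl-3a,4,7,7a-tetrahydro-1H-4,7-epithioindole 8,8-dioxide (racemic; 3a-H and 7a-H cis, pyrroline ring anti to the SO2 bridge) | CN1C=C[C@@H]2[C@H]1[C@@H]1C(Br)=C(Br)[C@H]2S1(=O)=O | intermediate (not isolated)
6 | cis-5,6-dibromo-1-methyl-3a,7a-dihydro-1H-indole (racemic; 3a-H and 7a-H on the same face) | CN1C=C[C@H]2C=C(Br)C(Br)=C[C@@H]12 | intermediate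
7 | 5,6-dibromo-1-methyl-1H-indole | Cn1ccc2cc(Br)c(Br)cc21 | intermediate
8 | 5,6-dibromo-3-chloro-1-methyl-1H-indole | Cn1cc(Cl)c2cc(Br)c(Br)cc21 | intermediate (not isolated)
9 | 5,6-dibromo-1-methyl-1,3-dihydro-2H-indol-2-one | CN1C(=O)Cc2cc(Br)c(Br)cc21 | intermediate
10 | [(2,5,6-tribromo-1-methyl-1H-indol-3-yl)methylidene]dimethylammonium bromide | C[N+](C)=Cc1c(Br)n(C)c2cc(Br)c(Br)cc12.[Br-] | intermediate (not isolated)
11 | 2,5,6-tribromo-1-methyl-1H-indole-3-carbaldehyde | Cn1c(Br)c(C=O)c2cc(Br)c(Br)cc21 | target

## Step count and least certain steps

Total step count: 5. Longest linear sequence: 5 steps (1 → 3 → 6 → 7 → 9 → 11); 4 is bought and enters in step 2.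

Step 2 (key step, proposed new method).
- What may go wrong: conjugate addition followed by re-aromatisation of the pyrrole (substitution) instead of ring closure, self-dimerisation of 3 outrunning the cross reaction, or a second cycloaddition at the enamine bond of 6.
- Why: the 2π partner has to give up its aromatic stabilisation, while the product is a better donor than 4.
- Fallback (known chemistry, different approach): the annulation is given up and the benzo ring is taken from a commercial indole whose C3 ester steers electrophilic bromination to C5 and C6. The detour does not start from a numbered compound, because 3 and 4 themselves are set aside. It sets out from commercial methyl 1H-indole-3-carboxylate F1, which with Br2 in AcOH should give methyl 5,6-dibromo-1H-indole-3-carboxylate F2. N-Methylation (NaH, MeI, DMF) would give methyl 5,6-dibromo-1-methyl-1H-indole-3-carboxylate F3. Saponification (NaOH, aq. MeOH) would give 5,6-dibromo-1-methyl-1H-indole-3-carboxylic acid F4, which loses CO2 on heating in acid. The detour comes back to the route at 7 and replaces steps 1 to 3.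

Step 1.
- What may go wrong: Diels–Alder self-dimerisation of the S-oxide 2 before the second oxygen transfer, or of 3 during concentration.
- Why: neither has a substituent on C2 or C5 to shield the diene.
- Fallback: it sets out from 1. Double silylation at C2/C5 (LDA, Me3SiCl, THF, −78 °C) would give 3,4-dibromo-2,5-bis(trimethylsilyl)thiophene F5. Its S-oxide cannot dimerise, so oxidation with mCPBA should give the storable 3,4-dibromo-2,5-bis(trimethylsilyl)thiophene 1,1-dioxide F6. Buffered fluoride (TBAF, AcOH, THF, −20 °C) would remove both silyl groups just before the cycloaddition. The detour comes back to the route at 3.

Step 4.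
- What may go wrong: incomplete hydrolysis of 8, or acid-induced halogen migration and oligomerisation during the forcing hydrolysis.
- Why: the two bromines lower the basicity of C3, so protonation there needs hot strong acid.
- Fallback: it sets out from 7. Pyridinium tribromide (about 3 equiv) in aqueous tert-butanol would over-oxidise the pyrrole ring to 3,3,5,6-tetrabromo-1-methyl-1,3-dihydro-2H-indol-2-one F7. Zn dust in AcOH at rt would then remove the two C3 bromines reductively while leaving the aryl bromides. The detour comes back to the route at 9.

Step 5.
- What may go wrong: stalling after C3 aminomethylenation without exchange of the lactam oxygen for bromine, or premature hydrolysis of the reagent.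
- Why: POBr3 is moisture-sensitive, and one reagent has to do two jobs on an electron-poor lactam.
- Fallback: it sets out from 9 and separates the two events. Condensation with DMF dimethyl acetal (PhMe, 80 °C) would give (E)-5,6-dibromo-3-[(dimethylamino)methylidene]-1-methyl-1,3-dihydro-2H-indol-2-one F8 (the geometry is of no consequence). F8 would then be deoxybrominated with POBr3 alone in CH2Cl2. The detour comes back to the route at 10, which is hydrolysed to 11 as before.

## Further compounds

F1 | step 2 | methyl 1H-indole-3-carboxylate | COC(=O)c1c[nH]c2ccccc12
F2 | step 2 | methyl 5,6-dibromo-1H-indole-3-carboxylate | COC(=O)c1c[nH]c2cc(Br)c(Br)cc12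
F3 | step 2 | methyl 5,6-dibromo-1-methyl-1H-indole-3-carboxylate | COC(=O)c1cn(C)c2cc(Br)c(Br)cc12
F4 | step 2 | 5,6-dibromo-1-methyl-1H-indole-3-carboxylic acid | OC(=O)c1cn(C)c2cc(Br)c(Br)cc12
F5 | step 1 | 3,4-dibromo-2,5-bis(trimethylsilyl)thiophene | C[Si](C)(C)c1sc([Si](C)(C)C)c(Br)c1Br
F6 | step 1 | 3,4-dibromo-2,5-bis(trimethylsilyl)thiophene 1,1-dioxide | C[Si](C)(C)C1=C(Br)C(Br)=C([Si](C)(C)C)S1(=O)=O
F7 | step 4 | 3,3,5,6-tetrabromo-1-methyl-1,3-dihydro-2H-indol-2-one | CN1C(=O)C(Br)(Br)c2cc(Br)c(Br)cc21
F8 | step 5 | (E)-5,6-dibromo-3-[(dimethylamino)methylidene]-1-methyl-1,3-dihydro-2H-indol-2-one | CN(C)/C=C1/C(=O)N(C)c2cc(Br)c(Br)cc21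
A1 | alternative 1 | 6,7-dibromo-3-diazo-1-methylquinoline-2,4(1H,3H)-dione | CN1C(=O)C(=[N+]=[N-])C(=O)c2cc(Br)c(Br)cc21
A2 | alternative 1 | methyl 5,6-dibromo-2-hydroxy-1-methyl-1H-indole-3-carboxylate | COC(=O)c1c(O)n(C)c2cc(Br)c(Br)cc12
A3 | alternative 2 | methyl 4,5-bis(bromoethynyl)-1-methyl-1H-pyrrole-2-carboxylate | COC(=O)c1cc(C#CBr)c(C#CBr)n1C
A4 | alternative 2 | methyl 5,6-dibromo-1-methyl-1H-indole-2-carboxylate | COC(=O)c1cc2cc(Br)c(Br)cc2n1C
A5 | alternative 3 | N-(2-acetyl-4,5-dibromophenyl)-N-methylformamide | CC(=O)c1cc(Br)c(Br)cc1N(C)C=O
A6 | alternative 3 | 5,6-dibromo-1,3-dimethyl-1H-indole | Cc1cn(C)c2cc(Br)c(Br)cc12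
A7 | alternative 3 | 2,5,6-tribromo-1,3-dimethyl-1H-indole | Cc1c(Br)n(C)c2cc(Br)c(Br)cc12
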